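All runs are simulated on assumed constants; scatter was added.

However long a flask is left, its target can stand at most at its charge of starting material, 100% of it. That ceiling was my first bound for each flask here, and the question was how much of the way 12 min gets.

| flask | starting material | protic impurity | free catalyst | remark | time |
|---|---|---|---|---|---|
| Friday's | 0.22 M | 0.010 M | 0.28 mM | run made earlier |  |
| alder | 0.20 M | 0.0200 M | 0.080 mM |  | 12 min |
| maple | 0.060 M | 0.0100 M | 0.28 mM |  | 12 min |
| cedar | 0.40 M | 0.00250 M | 0.20 mM |  | 12 min |
| ash | 0.20 M | 0.0100 M | 0.28 mM |  | 12 min |
| elm | 0.30 M | 0.0400 M | 0.60 mM |  | 12 min |

Friday's run (percent of the starting material charged)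

| time / min | target / % |
|---|---|
| 0.200 | 0.2 |
| 0.333 | 0 |
| 0.667 | 1.9 |
| 1.33 | 4.3 |
| 2.50 | 7.8 |

(each reading ± 0.5 percentage points)

- a reading or a percentage of target counts all its forms, free or not
- no earlier run changes the charge of free catalyst; that part of a forecast is a guess
- no earlier run changes the charge of protic impurity; that part of a forecast is a guess

1. all flasks from highest to lowest amount of target, in percent of the starting material charged, at 12 min (alder / maple / cedar / ash / elm)
2. the same order at 50 min (alder / maple / cedar / ash / elm)
3. the amount of target, in percent of the starting material charged of the flask you put first, at 12 min
4. the amount of target, in percent of the starting material charged of the flask you put last, at 12 min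

Friday's run rose nearly straight, to 7.8% at 2.50 min. From that last reading I took 24.5 /min, the turnover rate: target made per minute per catalyst charged. Both bounds below take the rate as proportional to the catalyst and set the protic impurity aside, and both steps are guesses, since no earlier run changes those charges.

From above, I let the catalyst stay busy, so target rises straight: turnover rate times catalyst times time, over the starting material. From below, I let the rate fall with the starting material, first order, using Friday's constant scaled by catalyst. Friday's readings stop at 7.8%, too early on the curve to choose between these.

For alder the bracket was narrow, 10.5% to 11.8%. For maple the straight line reaches the charge at 8.74 min, earlier than 12 min, so its bracket ran from 32.3% up to the ceiling, and my hand went no further. The lower line put elm at 56.6%, above maple. I leaned to the upper line, which ranks flasks by catalyst over starting material and puts maple first.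

The forecast gave maple > elm > ash > cedar > alder at 12 min and maple > cedar > ash > elm > alder at 50 min, with 40% for maple and 9% for alder, taking the rate “with partial saturation, which favours dilute maple in percent terms”. Its maple figure lay inside my bracket, and its alder figure lay below it.

The flasks gave maple > elm > ash > cedar > alder at 12 min and ash > elm > maple > cedar > alder at 50 min. Maple held 80.2%, inside the bracket, and alder held 12.0%, just above its upper bound.

    catalyst intermediate ⇌ free catalyst + target (K = 10.2 M, k = 26.6 /min)
    starting material + target ⇌ idle adduct, settled at all times (K = 9.50 /M)
    starting material + protic impurity → quenched substrate (k = 14.6 /M/min)
    starting material + free catalyst → catalyst intermediate (k = 2610 /M/min)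

In alder at 12.0 min, catalyst intermediate, the resting state, held 93.3% of the catalyst. The neighbouring flask is alder with 0.0480 mM of catalyst charged, read at the same time. For it the turnover rate gives 7.06% from above, and the first-order line gives 6.46% from below. That flask held catalyst intermediate at 93.9% of its catalyst, starting material at 78.4%, and target at 7.22%.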